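**Plan**

- Retrosynthesis: the silyl groups and the C3 hydroxyl (C3–O bond) come off first; ring C is then cut at C4a–C4, C4–C3 and O1–C2.
- Enabling feature: C4 of ring C is a lone carbonyl carbon between C4a of ring A and C3, so it can enter as carbon monoxide between an iodide on C4a and a terminal alkyne that supplies C3 and C2 with ring B; the phenol oxygen ortho to the iodide becomes O1.
- Ring A piece (iodophenol 8): from 3-hydroxy-4,5-dimethoxybenzaldehyde by silylation, Baeyer–Villiger oxidation, MOM-directed ortho-lithiation/iodination and MOM removal; the future C7 oxygen is marked as its TIPS ether from the first step.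
- Ring B piece (alkyne 16): the ArCH2–CH2 bond is made by B-alkyl Suzuki coupling of 3-bromo-4-methoxybenzaldehyde with a Roche-ester-derived alkene, and the alkyne by Ohira–Bestmann homologation.
- Forward order: rings A and B are bought; the side chain is joined to ring B, ring C is closed in one three-component operation, C3 is hydroxylated, and both silyl ethers are removed.
- Stereochemistry: the single (S) centre is the carbon skeleton of (R)-Roche ester, whose CH2OH stays the CH2OH of the target; no bond at this centre is broken, and the descriptor changes from R to S only through CIP priorities.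

Key step: step 11

**Route**

Step 1
Reactants: 1 3-hydroxy-4,5-dimethoxybenzaldehyde
Product: 2 3,4-dimethoxy-5-[(triisopropylsilyl)oxy]benzaldehyde
Conditions: TIPSCl, imidazole, DMF, rt
Reagents that add atoms: chlorotriisopropylsilane (TIPSCl), CC(C)[Si](Cl)(C(C)C)C(C)C
Why: Imidazole-promoted silylation of a phenol; the bulky aryl TIPS ether should survive the later peracid, organolithium, acid and amine steps and keeps the future C7 oxygen distinct from the two methyl ethers.

Step 2
Reactants: 2 3,4-dimethoxy-5-[(triisopropylsilyl)oxy]benzaldehyde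
Product: 4 3,4-dimethoxy-5-[(triisopropylsilyl)oxy]phenol, via aryl formate 3 (not isolated)
Conditions: mCPBA, CH2Cl2, 0 °C → rt; then Et3N (cat.), MeOH, rt
Reagents that add atoms: 3-chloroperoxybenzoic acid (mCPBA), OOC(=O)c1cccc(Cl)c1
Why: Baeyer–Villiger (Dakin-type) oxidation in which the electron-rich aryl group bearing a para methoxy migrates in preference to hydride, followed by mild methanolysis of the formate that leaves the aryl TIPS ether intact.

Step 3
Reactants: 4 3,4-dimethoxy-5-[(triisopropylsilyl)oxy]phenol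
Product: 5 [2,3-dimethoxy-5-(methoxymethoxy)phenoxy]triisopropylsilane
Conditions: MOMCl, i-Pr2NEt, CH2Cl2, 0 °C → rt
Reagents that add atoms: chloromethyl methyl ether (MOMCl), COCCl
Why: O-alkylation of the phenol with MOMCl installs a strong ortho-directing group for the lithiation that follows.

Step 4
Reactants: 5 [2,3-dimethoxy-5-(methoxymethoxy)phenoxy]triisopropylsilane
Product: 7 [4-iodo-2,3-dimethoxy-5-(methoxymethoxy)phenoxy]triisopropylsilane, via aryllithium 6 (not isolated)
Conditions: n-BuLi, THF, 0 °C; then I2, THF, −78 °C → rt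
Reagents that add atoms: iodine, II
Why: Directed ortho-metalation takes place at the position flanked by the two coordinating groups OMOM and OMe, the other ortho site being shielded by the bulky, poorly coordinating OTIPS group, and iodine traps aryllithium 6.

Step 5
Reactants: 7 [4-iodo-2,3-dimethoxy-5-(methoxymethoxy)phenoxy]triisopropylsilane
Product: 8 2-iodo-3,4-dimethoxy-5-[(triisopropylsilyl)oxy]phenol
Conditions: HCl (1.25 M in MeOH), CH2Cl2, 0 °C → rt
Reagents that add atoms: none
Why: Acid-catalysed acetal exchange with methanol cleaves the MOM ether under mild conditions that an aryl TIPS ether, aryl methyl ethers and the aryl iodide should tolerate.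

Step 6
Reactants: 9 methyl (2R)-3-hydroxy-2-methylpropanoate ((R)-Roche ester)
Product: 10 methyl (2R)-3-[(tert-butyldimethylsilyl)oxy]-2-methylpropanoate
Conditions: TBSCl, imidazole, CH2Cl2, 0 °C → rt
Reagents that add atoms: tert-butylchlorodimethylsilane (TBSCl), CC(C)(C)[Si](C)(C)Cl
Why: Standard silylation of a primary alcohol; the stereocentre is not involved.

Step 7
Reactants: 10 methyl (2R)-3-[(tert-butyldimethylsilyl)oxy]-2-methylpropanoate
Product: 11 (2R)-3-[(tert-butyldimethylsilyl)oxy]-2-methylpropanal
Conditions: i-Bu2AlH (1.05 equiv), CH2Cl2, −78 °C; MeOH, then aq. KNaC4H4O6 (potassium sodium tartrate)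
Reagents that add atoms: none
Why: Partial reduction of the ester with i-Bu2AlH stops at the tetrahedral aluminium hemiacetal at −78 °C and gives the aldehyde on work-up; the α-stereocentre is kept by working cold and using 11 at once.

Step 8
Reactants: 11 (2R)-3-[(tert-butyldimethylsilyl)oxy]-2-methylpropanal
Product: 12 tert-butyldimethyl{[(2S)-2-methylbut-3-en-1-yl]oxy}silane
Conditions: Ph3PCH3Br (1.3 equiv), KN(SiMe3)2 (1.2 equiv), THF, 0 °C; then 11, −78 °C → rt
Reagents that add atoms: methyltriphenylphosphonium bromide, C[P+](c1ccccc1)(c1ccccc1)c1ccccc1.[Br-]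
Why: Wittig methylenation with the ylide formed from a slight deficit of base, so that no free base enolises the α-methyl aldehyde; the stereocentre is carried over unchanged and only its descriptor changes from R to S.

Step 9
Reactants: 12 tert-butyldimethyl{[(2S)-2-methylbut-3-en-1-yl]oxy}silane; 13 3-bromo-4-methoxybenzaldehyde
Product: 15 3-{(3S)-4-[(tert-butyldimethylsilyl)oxy]-3-methylbutyl}-4-methoxybenzaldehyde, via alkylborane 14 (not isolated)
Conditions: 9-BBN-H (9-borabicyclo[3.3.1]nonane), THF, 0 °C → rt; then aq. K3PO4, 13, PdCl2(dppf) (5 mol %), DMF, 50 °C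
Reagents that add atoms: none
Why: Anti-Markovnikov hydroboration of the terminal alkene followed by B-alkyl Suzuki–Miyaura coupling with the aryl bromide; aqueous phosphate destroys residual B–H before the aldehyde is added, and the stereocentre, β to boron, is untouched.

Step 10
Reactants: 15 3-{(3S)-4-[(tert-butyldimethylsilyl)oxy]-3-methylbutyl}-4-methoxybenzaldehyde
Product: 16 tert-butyl{[(2S)-4-(5-ethynyl-2-methoxyphenyl)-2-methylbutyl]oxy}dimethylsilane
Conditions: dimethyl (1-diazo-2-oxopropyl)phosphonate, K2CO3, MeOH/THF, 0 °C → rt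
Reagents that add atoms: dimethyl (1-diazo-2-oxopropyl)phosphonate (Ohira–Bestmann reagent), COP(=O)(OC)C(=[N+]=[N-])C(C)=O
Why: Seyferth–Gilbert homologation in the Ohira–Bestmann variant converts the aryl aldehyde into the terminal alkyne under mild carbonate conditions to which the alkyl TBS ether and the non-enolisable stereocentre are inert.

Step 11
Reactants: 8 2-iodo-3,4-dimethoxy-5-[(triisopropylsilyl)oxy]phenol; 16 tert-butyl{[(2S)-4-(5-ethynyl-2-methoxyphenyl)-2-methylbutyl]oxy}dimethylsilane; 17 carbon monoxide
Product: 20 2-{3-[(3S)-4-(tert-butyldimethylsilyloxy)-3-methylbutyl]-4-methoxyphenyl}-5,6-dimethoxy-7-[(triisopropylsilyl)oxy]-4H-chromen-4-one, via ynone 18 (not isolated), via enaminone 19 (not isolated)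
Conditions: PdCl2(dppf) (5 mol %), CO (20 bar), Et2NH (solvent), 100–120 °C, autoclave
Reagents that add atoms: none
Why: Zerovalent palladium, generated in situ from PdCl2(dppf), inserts into the C–I bond of 8, CO insertion gives an aroyl complex of divalent palladium, and this couples with the amine-activated terminal alkyne 16 to release ynone 18 (C4a–C4 and C4–C3 formed). Diethylamine then adds to 18 to give enaminone 19, and the ortho phenol oxygen displaces the amine at the β-carbon by addition–elimination to form O1–C2; ring C, the only ring made, is thus closed at oxygen in a six-membered mode that is 6-endo with respect to the original alkyne and gives the aromatic 4-pyranone directly. The closest known reaction type is the palladium-catalysed carbonylative annulation of ortho-iodophenols with terminal alkynes to flavones and chromones. No stereocentre is formed, and the (S) centre of the side chain is remote from all reacting atoms. The step needs carbonylation to outrun direct alkynylation, which the CO pressure and the flanking OH and OMe groups favour because they retard direct coupling of the hindered arylpalladium more than CO insertion, and it needs six-membered flavone rather than five-membered aurone closure, which the secondary amine secures by routing the closure through 19. The ring A pattern cannot scramble, because the iodine placed in step 4 defines C4a and the adjacent hydroxyl defines O1.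

Step 12
Reactants: 20 2-{3-[(3S)-4-(tert-butyldimethylsilyloxy)-3-methylbutyl]-4-methoxyphenyl}-5,6-dimethoxy-7-[(triisopropylsilyl)oxy]-4H-chromen-4-one
Product: 23 2-{3-[(3S)-4-(tert-butyldimethylsilyloxy)-3-methylbutyl]-4-methoxyphenyl}-3-hydroxy-5,6-dimethoxy-7-[(triisopropylsilyl)oxy]-4H-chromen-4-one, via 3-lithioflavone 21 (not isolated), via 3-boronate 22 (not isolated)
Conditions: LiN(i-Pr)2, THF, −78 °C; B(OMe)3, −78 → 0 °C; then AcOH, 30% aq. H2O2, 0 °C → rt
Reagents that add atoms: hydrogen peroxide, OO
Why: Carbonyl-assisted vinylic deprotonation of the flavone at C3, borylation with B(OMe)3 and oxidative conversion of C–B into C–O is a known way from flavones to flavonols, and both silyl ethers should tolerate the amide base and the buffered peroxide.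

Step 13
Reactants: 23 2-{3-[(3S)-4-(tert-butyldimethylsilyloxy)-3-methylbutyl]-4-methoxyphenyl}-3-hydroxy-5,6-dimethoxy-7-[(triisopropylsilyl)oxy]-4H-chromen-4-one
Product: 24 3,7-dihydroxy-2-{3-[(3S)-4-hydroxy-3-methylbutyl]-4-methoxyphenyl}-5,6-dimethoxy-4H-chromen-4-one
Conditions: Bu4NF, AcOH, THF, 0 °C → rt
Reagents that add atoms: none
Why: Fluoride-induced desilylation removes the aryl TIPS ether and the primary TBS ether in one operation, and the acetic acid buffer keeps the base- and air-sensitive flavonol from standing as free phenoxide.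

**Compound list**

1 | 3-hydroxy-4,5-dimethoxybenzaldehyde | COc1cc(C=O)cc(O)c1OC | starting material
2 | 3,4-dimethoxy-5-[(triisopropylsilyl)oxy]benzaldehyde | COc1cc(C=O)cc(O[Si](C(C)C)(C(C)C)C(C)C)c1OC | intermediate
3 | 3,4-dimethoxy-5-[(triisopropylsilyl)oxy]phenyl formate (not isolated) | COc1cc(OC=O)cc(O[Si](C(C)C)(C(C)C)C(C)C)c1OC | intermediate
4 | 3,4-dimethoxy-5-[(triisopropylsilyl)oxy]phenol | COc1cc(O)cc(O[Si](C(C)C)(C(C)C)C(C)C)c1OC | intermediate
5 | [2,3-dimethoxy-5-(methoxymethoxy)phenoxy]triisopropylsilane | COCOc1cc(OC)c(OC)c(O[Si](C(C)C)(C(C)C)C(C)C)c1 | intermediate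
6 | {2,3-dimethoxy-6-(methoxymethoxy)-4-[(triisopropylsilyl)oxy]phenyl}lithium (not isolated) | [Li]c1c(OCOC)cc(O[Si](C(C)C)(C(C)C)C(C)C)c(OC)c1OC | intermediate
7 | [4-iodo-2,3-dimethoxy-5-(methoxymethoxy)phenoxy]triisopropylsilane | COCOc1cc(O[Si](C(C)C)(C(C)C)C(C)C)c(OC)c(OC)c1I | intermediate
8 | 2-iodo-3,4-dimethoxy-5-[(triisopropylsilyl)oxy]phenol | Oc1cc(O[Si](C(C)C)(C(C)C)C(C)C)c(OC)c(OC)c1I | intermediate
9 | methyl (2R)-3-hydroxy-2-methylpropanoate ((R)-Roche ester) | COC(=O)[C@H](C)CO | starting material
10 | methyl (2R)-3-[(tert-butyldimethylsilyl)oxy]-2-methylpropanoate | COC(=O)[C@H](C)CO[Si](C)(C)C(C)(C)C | intermediate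
11 | (2R)-3-[(tert-butyldimethylsilyl)oxy]-2-methylpropanal | O=C[C@H](C)CO[Si](C)(C)C(C)(C)C | intermediate
12 | tert-butyldimethyl{[(2S)-2-methylbut-3-en-1-yl]oxy}silane | C=C[C@H](C)CO[Si](C)(C)C(C)(C)C | intermediate
13 | 3-bromo-4-methoxybenzaldehyde | COc1ccc(C=O)cc1Br | starting material
14 | 9-{(3S)-4-[(tert-butyldimethylsilyl)oxy]-3-methylbutyl}-9-borabicyclo[3.3.1]nonane (not isolated) | C1CC2CCCC(C1)B2CC[C@H](C)CO[Si](C)(C)C(C)(C)C | intermediate
15 | 3-{(3S)-4-[(tert-butyldimethylsilyl)oxy]-3-methylbutyl}-4-methoxybenzaldehyde | COc1ccc(C=O)cc1CC[C@H](C)CO[Si](C)(C)C(C)(C)C | intermediate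
16 | tert-butyl{[(2S)-4-(5-ethynyl-2-methoxyphenyl)-2-methylbutyl]oxy}dimethylsilane | C#Cc1ccc(OC)c(CC[C@H](C)CO[Si](C)(C)C(C)(C)C)c1 | intermediate
17 | carbon monoxide | [C-]#[O+] | starting material
18 | 3-{3-[(3S)-4-(tert-butyldimethylsilyloxy)-3-methylbutyl]-4-methoxyphenyl}-1-{6-hydroxy-2,3-dimethoxy-4-[(triisopropylsilyl)oxy]phenyl}prop-2-yn-1-one (not isolated) | O=C(C#Cc1ccc(OC)c(CC[C@H](C)CO[Si](C)(C)C(C)(C)C)c1)c1c(O)cc(O[Si](C(C)C)(C(C)C)C(C)C)c(OC)c1OC | intermediate
19 | (2E)-3-{3-[(3S)-4-(tert-butyldimethylsilyloxy)-3-methylbutyl]-4-methoxyphenyl}-3-(diethylamino)-1-{6-hydroxy-2,3-dimethoxy-4-[(triisopropylsilyl)oxy]phenyl}prop-2-en-1-one (not isolated; drawn as the E isomer, either geometry closes to 20) | CCN(CC)/C(=C/C(=O)c1c(O)cc(O[Si](C(C)C)(C(C)C)C(C)C)c(OC)c1OC)c1ccc(OC)c(CC[C@H](C)CO[Si](C)(C)C(C)(C)C)c1 | intermediate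
20 | 2-{3-[(3S)-4-(tert-butyldimethylsilyloxy)-3-methylbutyl]-4-methoxyphenyl}-5,6-dimethoxy-7-[(triisopropylsilyl)oxy]-4H-chromen-4-one | COc1ccc(-c2cc(=O)c3c(OC)c(OC)c(O[Si](C(C)C)(C(C)C)C(C)C)cc3o2)cc1CC[C@H](C)CO[Si](C)(C)C(C)(C)C | intermediate
21 | 3-lithio derivative of flavone 20 (lithium on C3; not isolated) | COc1ccc(-c2oc3cc(O[Si](C(C)C)(C(C)C)C(C)C)c(OC)c(OC)c3c(=O)c2[Li])cc1CC[C@H](C)CO[Si](C)(C)C(C)(C)C | intermediate
22 | dimethyl (2-{3-[(3S)-4-(tert-butyldimethylsilyloxy)-3-methylbutyl]-4-methoxyphenyl}-5,6-dimethoxy-4-oxo-7-[(triisopropylsilyl)oxy]-4H-chromen-3-yl)boronate (not isolated) | COc1ccc(-c2oc3cc(O[Si](C(C)C)(C(C)C)C(C)C)c(OC)c(OC)c3c(=O)c2B(OC)OC)cc1CC[C@H](C)CO[Si](C)(C)C(C)(C)C | intermediate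
23 | 2-{3-[(3S)-4-(tert-butyldimethylsilyloxy)-3-methylbutyl]-4-methoxyphenyl}-3-hydroxy-5,6-dimethoxy-7-[(triisopropylsilyl)oxy]-4H-chromen-4-one | COc1ccc(-c2oc3cc(O[Si](C(C)C)(C(C)C)C(C)C)c(OC)c(OC)c3c(=O)c2O)cc1CC[C@H](C)CO[Si](C)(C)C(C)(C)C | intermediate
24 | 3,7-dihydroxy-2-{3-[(3S)-4-hydroxy-3-methylbutyl]-4-methoxyphenyl}-5,6-dimethoxy-4H-chromen-4-one (CNP0267774.1) | COc1ccc(-c2oc3cc(O)c(OC)c(OC)c3c(=O)c2O)cc1CC[C@H](C)CO | target

**Step count**

Total: 13 steps. Longest linear sequence: 8 steps (steps 1–5 or steps 6–10, each followed by steps 11–13).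

**Steps most likely to fail, with fallbacks**

Step 11. Several processes can compete: oxidative addition into the hindered, electron-rich C–I bond may be slow; the aroyl complex may be captured by diethylamine to give the amide; direct alkynylation without CO uptake may be followed by benzofuran closure; five-membered aurone closure may occur; and the aryl silyl ether may be lost at the reaction temperature. The fallback delivers C4 as an amide carbon without palladium or CO gas; it sets out from 16 and 8 and returns at ynone 18 and then 20. Alkyne 16 would be deprotonated (n-BuLi, THF, −78 °C) and acylated with N-methoxy-N-methylcarbamoyl chloride to give the Weinreb ynamide 3-{3-[(3S)-4-(tert-butyldimethylsilyloxy)-3-methylbutyl]-4-methoxyphenyl}-N-methoxy-N-methylprop-2-ynamide F1. Iodophenol 8 would be deprotonated with MeLi and submitted to iodine–lithium exchange with t-BuLi (THF, −78 °C) to give lithium 2-lithio-3,4-dimethoxy-5-[(triisopropylsilyl)oxy]phenolate F2. Addition of F2 to F1 should give a chelated tetrahedral adduct that releases ynone 18 on aqueous NH4Cl work-up. Ynone 18 would then be closed in a separate operation with Et2NH in EtOH (through 19) to give 20.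

Step 12. Deprotonation at C3 may be incomplete, the amide base may add to the pyranone and open it, or the boronate may be captured poorly and lose boron by protonation so that 20 is returned. The fallback sets out from 20 and returns at 23. The C2=C3 bond would be epoxidised with dimethyldioxirane (acetone/CH2Cl2, 0 °C) to give the 2,3-epoxide of flavone 20, 2,3-epoxy-2-{3-[(3S)-4-(tert-butyldimethylsilyloxy)-3-methylbutyl]-4-methoxyphenyl}-5,6-dimethoxy-7-[(triisopropylsilyl)oxy]chroman-4-one F3 (both cis-fused epoxide diastereomers). Catalytic p-TsOH in CH2Cl2 would open the epoxide at C2 and, after loss of the C3 proton, should give flavonol 23 (a known epoxidation/isomerisation route from flavones to flavonols).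

Step 8. The basic ylide may enolise the α-methyl aldehyde and erode the enantiomeric purity, and the volatile alkene may be lost on concentration. The fallback replaces the ylide by a two-stage Peterson olefination; it sets out from 11 and returns at 12. Addition of Me3SiCH2MgCl (Et2O, −78 °C), a weakly basic and strongly nucleophilic reagent, should give the β-hydroxysilane (3R)-4-[(tert-butyldimethylsilyl)oxy]-3-methyl-1-(trimethylsilyl)butan-2-ol F4 (both C2 epimers, of no consequence). KH in THF would then bring about the syn elimination to alkene 12, which is taken on in solution to step 9.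

**Further compounds**

F1 | step 11 | 3-{3-[(3S)-4-(tert-butyldimethylsilyloxy)-3-methylbutyl]-4-methoxyphenyl}-N-methoxy-N-methylprop-2-ynamide | CON(C)C(=O)C#Cc1ccc(OC)c(CC[C@H](C)CO[Si](C)(C)C(C)(C)C)c1
F2 | step 11 | lithium 2-lithio-3,4-dimethoxy-5-[(triisopropylsilyl)oxy]phenolate | [Li]Oc1cc(O[Si](C(C)C)(C(C)C)C(C)C)c(OC)c(OC)c1[Li]
F3 | step 12 | 2,3-epoxy-2-{3-[(3S)-4-(tert-butyldimethylsilyloxy)-3-methylbutyl]-4-methoxyphenyl}-5,6-dimethoxy-7-[(triisopropylsilyl)oxy]chroman-4-one (both cis-fused epoxide diastereomers) | COc1ccc(C23OC2C(=O)c2c(OC)c(OC)c(O[Si](C(C)C)(C(C)C)C(C)C)cc2O3)cc1CC[C@H](C)CO[Si](C)(C)C(C)(C)C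
F4 | step 8 | (3R)-4-[(tert-butyldimethylsilyl)oxy]-3-methyl-1-(trimethylsilyl)butan-2-ol (both C2 epimers) | C[Si](C)(C)CC(O)[C@H](C)CO[Si](C)(C)C(C)(C)C
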